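**Retrosynthetic overview**

1. 8-Prenylcatechin 16 ⇐ global desilylation ⇐ C8–prenyl bond by linear-selective Negishi coupling on 8-bromide 14 ⇐ bromination at C8 of silylated catechin 12. The prenyl group comes last because the peracid of step 7 would epoxidize it.
2. C3–OH of 12 ⇐ Baeyer–Villiger excision (retention) of a temporary formyl group on C3 of chroman-3-carbaldehyde 10.
3. Ring C of 10 ⇐ C2–C3 bond, made by an amine-catalysed 1,5-hydride shift/ring closure of the achiral cinnamaldehyde 7. 7 ⇐ Wittig and Mitsunobu reactions on two hydroxybenzaldehydes. Rings A and B are bought intact; ring C is the only ring formed (step 6).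
4. Enabling feature: in 7 the C2 methylene lies between O1 and the electron-rich ring B (hydridic C–H) and sits 1,5 to C4, the β-carbon of the enal on ring A (C2–O1–C8a–C4a–C4). The shift delivers C4 as CH2 and turns C2 into an oxocarbenium carbon and C3 into an enamine carbon, which then join.

Key step: step 6

Abbreviations: TBS = tert-butyldimethylsilyl; OTBS = tert-butyldimethylsilyloxy.

Assumption: one enantiomer of the imidazolidinone is taken to give the (2S,3S)-aldehyde 10; the sense of induction of this new step cannot be derived with certainty, so that enantiomer is assigned by a test reaction.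

**Route**

Step 1
Reactants: 1 3,4-dihydroxybenzaldehyde
Product: 2 3,4-bis(OTBS)benzaldehyde
Conditions: TBSCl (2.3 equiv), imidazole, DMF, rt
Reagents that add atoms: tert-butyldimethylsilyl chloride, C[Si](C)(Cl)C(C)(C)C
Why: O-silylation of both catechol hydroxyls gives protection that is removed by fluoride (no hydrogenation, no strong acid) and keeps ring B electron-rich for the later hydride transfer.

Step 2
Reactants: 2 3,4-bis(OTBS)benzaldehyde
Product: 3 [3,4-bis(OTBS)phenyl]methanol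
Conditions: NaBH4, MeOH/THF, 0 °C
Reagents that add atoms: none
Why: Borohydride reduction of the aryl aldehyde to the benzylic alcohol, under which aryl silyl ethers should survive at 0 °C.

Step 3
Reactants: 4 2,4,6-trihydroxybenzaldehyde
Product: 5 2-hydroxy-4,6-bis(OTBS)benzaldehyde
Conditions: TBSCl (2.05 equiv), imidazole, DMF/CH2Cl2, 0 °C
Reagents that add atoms: tert-butyldimethylsilyl chloride, C[Si](C)(Cl)C(C)(C)C
Why: Selective O-silylation: the para and one ortho hydroxyl react, the last ortho hydroxyl is held in a hydrogen bond to the formyl group and reacts slowest, and the two ortho hydroxyls are equivalent so no regiochemical question arises.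

Step 4
Reactants: 5 2-hydroxy-4,6-bis(OTBS)benzaldehyde; 3 [3,4-bis(OTBS)phenyl]methanol
Product: 6 2-{[3,4-bis(OTBS)phenyl]methoxy}-4,6-bis(OTBS)benzaldehyde
Conditions: PPh3, DIAD, THF, 0 °C to rt
Reagents that add atoms: none
Why: Mitsunobu etherification of the acidic salicylaldehyde hydroxyl with the primary benzylic alcohol forms the O1–C2 bond under neutral conditions that spare aryl silyl ethers.

Step 5
Reactants: 6 2-{[3,4-bis(OTBS)phenyl]methoxy}-4,6-bis(OTBS)benzaldehyde
Product: 7 (E)-3-[2-{[3,4-bis(OTBS)phenyl]methoxy}-4,6-bis(OTBS)phenyl]prop-2-enal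
Conditions: Ph3P=CHCHO, toluene, 90 °C
Reagents that add atoms: (triphenylphosphoranylidene)acetaldehyde, O=CC=P(c1ccccc1)(c1ccccc1)c1ccccc1
Why: Wittig olefination with the stabilized formylmethylene ylide should give the (E)-enal, adding C3 and the temporary formyl carbon to C4.

Step 6
Reactants: 7 (E)-3-[2-{[3,4-bis(OTBS)phenyl]methoxy}-4,6-bis(OTBS)phenyl]prop-2-enal
Product: 10 (2S,3S)-2-[3,4-bis(OTBS)phenyl]-5,7-bis(OTBS)-3,4-dihydro-2H-chromene-3-carbaldehyde (2,3-trans), via iminium ion 8 (not isolated), via oxocarbenium enamine 9 (not isolated)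
Conditions: cis-5-benzyl-2-tert-butyl-3-methylimidazolidin-4-one (20 mol %, the enantiomer that leads to the required configuration of 10), CF3CO2H (20 mol %), ClCH2CH2Cl, 40–60 °C; crude 10 taken on directly
Reagents that add atoms: none
Why: Proposed new method: the amine condenses with 7 to iminium ion 8, whose β-carbon C4 (twisted out of the plane of ring A by the two ortho oxygen substituents, so that its p lobe points at the ether methylene) takes a hydride from C2 in a suprafacial 1,5-shift through a six-membered transition state, giving the ring-B-stabilised aryloxycarbenium ion and the (E)-enamine of 9; the enamine carbon C3 then adds to C2 and hydrolysis releases 10 and the catalyst, so that one operation forms the C2–C3 bond, closes ring C, reduces C4 to CH2 and sets both stereocenters from an achiral isomer. The closest known reaction types are the Lewis-acid-promoted 1,5-hydride shift/cyclization of ortho-benzyloxy benzylidene malonates to 2-arylchroman-3,3-diesters and the secondary-amine-catalysed enantioselective hydride shift/ring closure of ortho-dialkylamino cinnamaldehydes; what is new is iminium activation combined with an acyclic benzyl aryl ether as the hydride donor. Ring C closes in a 6-(enolexo)-endo-trig mode (enamine carbon onto the endocyclic C=O+ bond). C2 is set in the C–C bond formation: the oxocarbenium ion is born on the enamine face left open by the benzyl group of the catalyst and, held by the O1–C8a–C4a–C4 tether, should close through a chair-like transition state with ring B pseudo-equatorial before it can rotate; C3 remains epimerizable through the enamine and should settle trans to ring B (both substituents pseudo-equatorial). The step needs the hydride shift to outrun acid cleavage of the electron-rich benzyl ether and capture of the oxocarbenium ion by water, which the hydridic C2–H (para-silyloxy group of ring B plus O1), the intramolecular six-membered delivery and the weakly acidic ammonium salt should secure.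

Step 7
Reactants: 10 (2S,3S)-2-[3,4-bis(OTBS)phenyl]-5,7-bis(OTBS)-3,4-dihydro-2H-chromene-3-carbaldehyde
Product: 12 (2R,3S)-2-[3,4-bis(OTBS)phenyl]-5,7-bis(OTBS)-3,4-dihydro-2H-chromen-3-ol, via formate 11 (not isolated)
Conditions: mCPBA, NaHCO3, CH2Cl2, 0 °C to rt; then MeOH, Et3N, 0 °C to rt
Reagents that add atoms: 3-chloroperoxybenzoic acid (mCPBA), O=C(OO)c1cccc(Cl)c1
Why: Baeyer–Villiger oxidation of the α-branched aldehyde, in which the secondary carbon C3 migrates to oxygen with retention, converts the temporary formyl group into a formate that mild methanolysis cleaves to the 3-hydroxyl of the catechin series.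

Step 8
Reactants: 12 (2R,3S)-2-[3,4-bis(OTBS)phenyl]-5,7-bis(OTBS)-3,4-dihydro-2H-chromen-3-ol
Product: 13 (2R,3S)-8-bromo-2-[3,4-bis(OTBS)phenyl]-5,7-bis(OTBS)-3,4-dihydro-2H-chromen-3-ol
Conditions: NBS (1.0 equiv), CH2Cl2, −78 to 0 °C, dark
Reagents that add atoms: N-bromosuccinimide, O=C1CCC(=O)N1Br
Why: Electrophilic aromatic bromination of the phloroglucinol-type ring A should go to C8 (between the 7-silyloxy group and O1) in preference to the more hindered C6 (between two bulky silyloxy groups), the selectivity known for O-benzylated catechins.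

Step 9
Reactants: 13 (2R,3S)-8-bromo-2-[3,4-bis(OTBS)phenyl]-5,7-bis(OTBS)-3,4-dihydro-2H-chromen-3-ol
Product: 14 (2R,3S)-8-bromo-2-[3,4-bis(OTBS)phenyl]-3,5,7-tris(OTBS)chromane
Conditions: TBSOTf, 2,6-lutidine, CH2Cl2, 0 °C
Reagents that add atoms: tert-butyldimethylsilyl trifluoromethanesulfonate, C[Si](C)(OS(=O)(=O)C(F)(F)F)C(C)(C)C
Why: Silylation of the secondary alcohol with the silyl triflate removes the acidic proton before the organozinc coupling and leaves a single type of protecting group for the last step.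

Step 10
Reactants: 14 (2R,3S)-8-bromo-2-[3,4-bis(OTBS)phenyl]-3,5,7-tris(OTBS)chromane
Product: 15 (2R,3S)-2-[3,4-bis(OTBS)phenyl]-3,5,7-tris(OTBS)-8-(3-methylbut-2-en-1-yl)chromane
Conditions: 1-bromo-3-methylbut-2-ene, Zn, LiCl, THF, 0 °C; then 14, Pd(OAc)2 (2 mol %), CPhos (4 mol %), THF, rt
Reagents that add atoms: (3-methylbut-2-en-1-yl)zinc bromide, CC(C)=CC[Zn]Br (made in the flask from 1-bromo-3-methylbut-2-ene, CC(C)=CCBr, and Zn)
Why: Negishi coupling of the aryl bromide with prenylzinc bromide under a bulky biarylphosphine–palladium catalyst, a system known to couple 3,3-disubstituted allylzinc reagents through the primary terminus, should give the linear prenyl arene under neutral conditions that spare the silyl ethers.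

Step 11
Reactants: 15 (2R,3S)-2-[3,4-bis(OTBS)phenyl]-3,5,7-tris(OTBS)-8-(3-methylbut-2-en-1-yl)chromane
Product: 16 8-prenylcatechin, (2R,3S)-2-(3,4-dihydroxyphenyl)-8-(3-methylbut-2-en-1-yl)-3,4-dihydro-2H-chromene-3,5,7-triol
Conditions: TBAF, AcOH (1:1, excess), THF, 0 °C to rt, argon
Reagents that add atoms: none
Why: Fluoride-mediated desilylation buffered with acetic acid removes all five silyl groups without hydrogenation or strong acid, so the prenyl alkene, the air-sensitive polyphenol and the C2 and C3 stereocenters should be untouched.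

**Compound list**

1 | 3,4-dihydroxybenzaldehyde | O=Cc1ccc(O)c(O)c1 | starting material
2 | 3,4-bis(OTBS)benzaldehyde | O=Cc1ccc(O[Si](C)(C)C(C)(C)C)c(O[Si](C)(C)C(C)(C)C)c1 | intermediate
3 | [3,4-bis(OTBS)phenyl]methanol | OCc1ccc(O[Si](C)(C)C(C)(C)C)c(O[Si](C)(C)C(C)(C)C)c1 | intermediate
4 | 2,4,6-trihydroxybenzaldehyde | O=Cc1c(O)cc(O)cc1O | starting material
5 | 2-hydroxy-4,6-bis(OTBS)benzaldehyde | O=Cc1c(O)cc(O[Si](C)(C)C(C)(C)C)cc1O[Si](C)(C)C(C)(C)C | intermediate
6 | 2-{[3,4-bis(OTBS)phenyl]methoxy}-4,6-bis(OTBS)benzaldehyde | O=Cc1c(OCc2ccc(O[Si](C)(C)C(C)(C)C)c(O[Si](C)(C)C(C)(C)C)c2)cc(O[Si](C)(C)C(C)(C)C)cc1O[Si](C)(C)C(C)(C)C | intermediate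
7 | (E)-3-[2-{[3,4-bis(OTBS)phenyl]methoxy}-4,6-bis(OTBS)phenyl]prop-2-enal | O=C/C=C/c1c(OCc2ccc(O[Si](C)(C)C(C)(C)C)c(O[Si](C)(C)C(C)(C)C)c2)cc(O[Si](C)(C)C(C)(C)C)cc1O[Si](C)(C)C(C)(C)C | intermediate
8 | iminium ion of 7 with the cis-imidazolidinone, trifluoroacetate salt (not isolated; the SMILES of 8 and 9 omit the configuration of the catalyst) | CN1C(=O)C(Cc2ccccc2)[N+](=C/C=C/c2c(OCc3ccc(O[Si](C)(C)C(C)(C)C)c(O[Si](C)(C)C(C)(C)C)c3)cc(O[Si](C)(C)C(C)(C)C)cc2O[Si](C)(C)C(C)(C)C)C1C(C)(C)C.[O-]C(=O)C(F)(F)F | intermediate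
9 | aryloxycarbenium ion/(E)-enamine formed from 8 by the 1,5-hydride shift, trifluoroacetate salt (not isolated) | CN1C(=O)C(Cc2ccccc2)N(/C=C/Cc2c([O+]=Cc3ccc(O[Si](C)(C)C(C)(C)C)c(O[Si](C)(C)C(C)(C)C)c3)cc(O[Si](C)(C)C(C)(C)C)cc2O[Si](C)(C)C(C)(C)C)C1C(C)(C)C.[O-]C(=O)C(F)(F)F | intermediate
10 | (2S,3S)-2-[3,4-bis(OTBS)phenyl]-5,7-bis(OTBS)-3,4-dihydro-2H-chromene-3-carbaldehyde | c1c(O[Si](C)(C)C(C)(C)C)cc(O[Si](C)(C)C(C)(C)C)c2c1O[C@H](c1ccc(O[Si](C)(C)C(C)(C)C)c(O[Si](C)(C)C(C)(C)C)c1)[C@@H](C=O)C2 | intermediate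
11 | (2R,3S)-2-[3,4-bis(OTBS)phenyl]-5,7-bis(OTBS)-3,4-dihydro-2H-chromen-3-yl formate (not isolated) | c1c(O[Si](C)(C)C(C)(C)C)cc(O[Si](C)(C)C(C)(C)C)c2c1O[C@H](c1ccc(O[Si](C)(C)C(C)(C)C)c(O[Si](C)(C)C(C)(C)C)c1)[C@@H](OC=O)C2 | intermediate
12 | (2R,3S)-2-[3,4-bis(OTBS)phenyl]-5,7-bis(OTBS)-3,4-dihydro-2H-chromen-3-ol | c1c(O[Si](C)(C)C(C)(C)C)cc(O[Si](C)(C)C(C)(C)C)c2c1O[C@H](c1ccc(O[Si](C)(C)C(C)(C)C)c(O[Si](C)(C)C(C)(C)C)c1)[C@@H](O)C2 | intermediate
13 | (2R,3S)-8-bromo-2-[3,4-bis(OTBS)phenyl]-5,7-bis(OTBS)-3,4-dihydro-2H-chromen-3-ol | Brc1c(O[Si](C)(C)C(C)(C)C)cc(O[Si](C)(C)C(C)(C)C)c2c1O[C@H](c1ccc(O[Si](C)(C)C(C)(C)C)c(O[Si](C)(C)C(C)(C)C)c1)[C@@H](O)C2 | intermediate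
14 | (2R,3S)-8-bromo-2-[3,4-bis(OTBS)phenyl]-3,5,7-tris(OTBS)chromane | Brc1c(O[Si](C)(C)C(C)(C)C)cc(O[Si](C)(C)C(C)(C)C)c2c1O[C@H](c1ccc(O[Si](C)(C)C(C)(C)C)c(O[Si](C)(C)C(C)(C)C)c1)[C@@H](O[Si](C)(C)C(C)(C)C)C2 | intermediate
15 | (2R,3S)-2-[3,4-bis(OTBS)phenyl]-3,5,7-tris(OTBS)-8-(3-methylbut-2-en-1-yl)chromane | CC(C)=CCc1c(O[Si](C)(C)C(C)(C)C)cc(O[Si](C)(C)C(C)(C)C)c2c1O[C@H](c1ccc(O[Si](C)(C)C(C)(C)C)c(O[Si](C)(C)C(C)(C)C)c1)[C@@H](O[Si](C)(C)C(C)(C)C)C2 | intermediate
16 | 8-prenylcatechin, (2R,3S)-2-(3,4-dihydroxyphenyl)-8-(3-methylbut-2-en-1-yl)-3,4-dihydro-2H-chromene-3,5,7-triol | CC(C)=CCc1c(O)cc(O)c2c1O[C@H](c1ccc(O)c(O)c1)[C@@H](O)C2 | target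

**Step count and risks**

Total step count: 11. Longest linear sequence: 10 steps (from 1 through steps 1, 2 and 4–11); 9 steps from 4.

Steps most likely to fail:

1. Step 6 (proposed new method). The hydride shift may not start, because the electron-rich ring A lowers the electrophilicity of the iminium ion. Ring closure may also occur with poor facial control at C2, or acid-induced loss of the benzyl ether may win. Fallback, by the known amine-catalysed oxa-Michael/aldol condensation, setting out from 2 and 5 and coming back at 10: Wittig reaction of 2 with Ph3P=CHCHO should give (E)-3-[3,4-bis(OTBS)phenyl]prop-2-enal F1. F1 and salicylaldehyde 5 with α,α-diphenylprolinol trimethylsilyl ether (the enantiomer that gives the 2R series) and 2-nitrobenzoic acid in toluene should give (2R)-2-[3,4-bis(OTBS)phenyl]-5,7-bis(OTBS)-2H-chromene-3-carbaldehyde F2, with C2 set in the iminium-controlled oxa-Michael step. Conjugate transfer hydrogenation of F2 (Hantzsch ester, dibenzylammonium trifluoroacetate, THF) and equilibration of C3 to trans then rejoin the route at 10.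

2. Step 7. In the peracid adduct hydrogen may migrate instead of C3, which leads to the carboxylic acid, or the electron-rich rings may be oxidized on long exposure. Fallback, setting out from 10 and coming back at 12: MeMgBr (THF, −78 °C) should give 1-[(2S,3R)-2-[3,4-bis(OTBS)phenyl]-5,7-bis(OTBS)-3,4-dihydro-2H-chromen-3-yl]ethan-1-ol F3 (carbinol epimers). Dess–Martin periodinane should give the methyl ketone 1-[(2S,3S)-2-[3,4-bis(OTBS)phenyl]-5,7-bis(OTBS)-3,4-dihydro-2H-chromen-3-yl]ethan-1-one F4. Its Baeyer–Villiger oxidation (mCPBA, NaHCO3), where the secondary carbon migrates in preference to methyl, should give (2R,3S)-2-[3,4-bis(OTBS)phenyl]-5,7-bis(OTBS)-3,4-dihydro-2H-chromen-3-yl acetate F5 with retention. i-Bu2AlH (CH2Cl2, −78 °C) cleaves the acetate to 12.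

3. Step 10. Oxidative addition at the electron-rich bromide with two ortho substituents may be slow, with protodebromination, or the prenyl unit may couple through its tertiary terminus. Fallback, setting out from 14 and coming back at 15: Stille coupling with allyltributylstannane (Pd(PPh3)4, LiCl, DMF, 90 °C) should give (2R,3S)-8-allyl-2-[3,4-bis(OTBS)phenyl]-3,5,7-tris(OTBS)chromane F6. Cross-metathesis of F6 with 2-methylbut-2-ene (second-generation Grubbs catalyst, CH2Cl2, 40 °C) then gives 15.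

**Further compounds**

F1 | step 6 | (E)-3-[3,4-bis(OTBS)phenyl]prop-2-enal | O=C/C=C/c1ccc(O[Si](C)(C)C(C)(C)C)c(O[Si](C)(C)C(C)(C)C)c1
F2 | step 6 | (2R)-2-[3,4-bis(OTBS)phenyl]-5,7-bis(OTBS)-2H-chromene-3-carbaldehyde | c1c(O[Si](C)(C)C(C)(C)C)cc(O[Si](C)(C)C(C)(C)C)c2c1O[C@H](c1ccc(O[Si](C)(C)C(C)(C)C)c(O[Si](C)(C)C(C)(C)C)c1)C(C=O)=C2
F3 | step 7 | 1-[(2S,3R)-2-[3,4-bis(OTBS)phenyl]-5,7-bis(OTBS)-3,4-dihydro-2H-chromen-3-yl]ethan-1-ol (carbinol epimers) | c1c(O[Si](C)(C)C(C)(C)C)cc(O[Si](C)(C)C(C)(C)C)c2c1O[C@H](c1ccc(O[Si](C)(C)C(C)(C)C)c(O[Si](C)(C)C(C)(C)C)c1)[C@@H](C(C)O)C2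
F4 | step 7 | 1-[(2S,3S)-2-[3,4-bis(OTBS)phenyl]-5,7-bis(OTBS)-3,4-dihydro-2H-chromen-3-yl]ethan-1-one | c1c(O[Si](C)(C)C(C)(C)C)cc(O[Si](C)(C)C(C)(C)C)c2c1O[C@H](c1ccc(O[Si](C)(C)C(C)(C)C)c(O[Si](C)(C)C(C)(C)C)c1)[C@@H](C(C)=O)C2
F5 | step 7 | (2R,3S)-2-[3,4-bis(OTBS)phenyl]-5,7-bis(OTBS)-3,4-dihydro-2H-chromen-3-yl acetate | c1c(O[Si](C)(C)C(C)(C)C)cc(O[Si](C)(C)C(C)(C)C)c2c1O[C@H](c1ccc(O[Si](C)(C)C(C)(C)C)c(O[Si](C)(C)C(C)(C)C)c1)[C@@H](OC(C)=O)C2
F6 | step 10 | (2R,3S)-8-allyl-2-[3,4-bis(OTBS)phenyl]-3,5,7-tris(OTBS)chromane | C=CCc1c(O[Si](C)(C)C(C)(C)C)cc(O[Si](C)(C)C(C)(C)C)c2c1O[C@H](c1ccc(O[Si](C)(C)C(C)(C)C)c(O[Si](C)(C)C(C)(C)C)c1)[C@@H](O[Si](C)(C)C(C)(C)C)C2
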